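**Plan**
- Retrosynthetic cuts, in order: the O8–acyl bond of the ferulate; the C1=C10 double bond (back to a C1 methylidene and a C9 methallyl group); C6–C7 (a C6 electrophile plus a β-hydroxy ester dianion); the two C11–CH3 bonds (ester plus MeMgBr).
- Forward: the cyclopentane (C1–C5) is made first from (S)-citronellal, the chain is joined at C6–C7, the C11 carbinol is built, the seven-membered ring is closed last at C1=C10 by ring-closing metathesis, and O8 is acylated at the end.
- Enabling feature: C1 and C10 are the two fully substituted sp2 carbons of the only ring olefin (endocyclic in the seven-membered ring, exocyclic to the five-membered ring) and bear only carbon neighbours. Each can therefore be carried as a terminal =CH2 and joined without stereochemical consequence. The O8/O11 1,3-diol is tied as an acetonide (a temporary six-membered ring) that holds the C6 and C9 arms gauche for closure.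
- Stereochemistry: C4 is bought ((S)-citronellal) and relays C5 (hydroboration anti to the C4 methyl). C8 is bought (ethyl (R)-4-chloro-3-hydroxybutanoate) and relays C7 (anti alkylation of the chelated dianion).

Key step: step 12

Remark: guaiane numbering is used (five-membered ring C1–C5, seven-membered ring C1, C5–C10, carbinol carbon C11). The target SMILES is read as 4S,5S,7S,8S: C4 methyl cis to the C5–C6 bond, H5 and H7 cis, O8 trans to the C7 side chain.

**Step 1**
Reactants: 1 (S)-citronellal [(3S)-3,7-dimethyloct-6-enal]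
Product: 2 (3S)-3,7-dimethyl-2-methylideneoct-6-enal
Conditions: 37% aq. CH2O, pyrrolidine (10 mol %), propionic acid (10 mol %), i-PrOH, 45 °C
Reagents that add atoms: formaldehyde, C=O
Why: Amine/acid-catalysed Mannich-type α-methylenation of the aldehyde installs the 2-methylidene group, and the C4 stereocenter is β to the carbonyl and cannot epimerize.

**Step 2**
Reactants: 2 (3S)-3,7-dimethyl-2-methylideneoct-6-enal
Product: 3 (5S)-5-methylcyclopent-1-ene-1-carbaldehyde
Conditions: RuCl2(=CHPh)(PCy3)(H2IMes) (second-generation Grubbs catalyst, 2 mol %), CH2Cl2, 40 °C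
Reagents that add atoms: none
Why: Ring-closing metathesis between the 1,1-disubstituted enal olefin and the prenyl terminus closes the cyclopentene with loss of 2-methylpropene, forming no stereocenter and leaving C4 untouched.

**Step 3**
Reactants: 3 (5S)-5-methylcyclopent-1-ene-1-carbaldehyde
Product: 5 (1S,2R,3S)-2-(hydroxymethyl)-3-methylcyclopentan-1-ol, via bisborylated intermediate 4 (not isolated)
Conditions: BH3·THF (3 equiv), THF, 0 °C to rt; then 3 M NaOH, 30% H2O2, 0 °C to rt
Reagents that add atoms: hydrogen peroxide, OO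
Why: Borane reduces the aldehyde and then adds syn and anti-Markovnikov to the trisubstituted ring olefin from the face opposite the C4 methyl (hydroboration–oxidation), so H is delivered to C5 trans to the methyl (C6 arm cis to it) and oxidation with retention should give the C1 hydroxyl trans to the C6 arm.

**Step 4**
Reactants: 5 (1S,2R,3S)-2-(hydroxymethyl)-3-methylcyclopentan-1-ol
Product: 7 (4aR,5S,7aS)-5-methylhexahydrocyclopenta[d][1,3,2]dioxathiine 2,2-dioxide (trans-fused cyclic sulfate of 5), via cyclic sulfite 6 (not isolated)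
Conditions: SOCl2, Et3N, CH2Cl2, 0 °C; then RuCl3·3H2O (1 mol %), NaIO4, MeCN/H2O, 0 °C
Reagents that add atoms: thionyl chloride, O=S(Cl)Cl; sodium periodate, [Na+].[O-]I(=O)(=O)=O
Why: Cyclic sulfite formation followed by RuCl3-catalysed periodate oxidation (cyclic sulfate synthesis) turns the primary C6–O bond into a leaving group and masks O1 in the same temporary ring, without touching a stereocenter.

**Step 5**
Reactants: 8 ethyl (3R)-4-chloro-3-hydroxybutanoate
Product: 9 ethyl 2-[(2R)-oxiran-2-yl]acetate
Conditions: Ag2O, DME, 65 °C, dark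
Reagents that add atoms: none
Why: Silver-assisted halohydrin-to-epoxide closure (intramolecular Williamson reaction) displaces the primary chloride, so the carbinol stereocenter (future C8) is retained.

**Step 6**
Reactants: 9 ethyl 2-[(2R)-oxiran-2-yl]acetate
Product: 10 ethyl (3S)-3-hydroxy-5-methylhex-5-enoate
Conditions: CH2=C(CH3)MgBr (1.5 equiv), CuI (10 mol %), THF, −40 to −20 °C
Reagents that add atoms: isopropenylmagnesium bromide, CC(=C)[Mg]Br
Why: Copper-catalysed Grignard opening of the terminal epoxide at its CH2 carbon (SN2) installs the C9–C10 methallyl unit and leaves the carbinol configuration unchanged.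

**Step 7**
Reactants: 10 ethyl (3S)-3-hydroxy-5-methylhex-5-enoate; 7 cyclic sulfate
Product: 13 ethyl (2S,3S)-3-hydroxy-2-{[(1S,2S,5S)-2-hydroxy-5-methylcyclopentyl]methyl}-5-methylhex-5-enoate, via dilithio dianion 11 (not isolated), via lithium alkyl sulfate 12 (not isolated)
Conditions: LDA (2.1 equiv), THF, −78 to −30 °C; 7, DMPU, −78 to 0 °C; then aq. H2SO4 (to pH 1), THF, rt
Reagents that add atoms: none
Why: Fráter–Seebach alkylation: the lithium-chelated alkoxide-enolate is alkylated by the primary carbon of the cyclic sulfate on the face anti to the C9 substituent, which should set C7 anti to the C8 hydroxyl, and acid hydrolysis of the alkyl sulfate (S–O cleavage) frees the C1 hydroxyl with retention.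

**Step 8**
Reactants: 13 ethyl (2S,3S)-3-hydroxy-2-{[(1S,2S,5S)-2-hydroxy-5-methylcyclopentyl]methyl}-5-methylhex-5-enoate
Product: 14 (3S,4S)-3-{[(1S,2S,5S)-2-hydroxy-5-methylcyclopentyl]methyl}-2,6-dimethylhept-6-ene-2,4-diol
Conditions: MeMgBr (6 equiv), THF, 0 °C to rt
Reagents that add atoms: methylmagnesium bromide, C[Mg]Br
Why: Double Grignard addition to the ester builds the C11 dimethylcarbinol, the O8 alkoxide disfavouring enolization at C7, and no stereocenter is formed.

**Step 9**
Reactants: 14 (3S,4S)-3-{[(1S,2S,5S)-2-hydroxy-5-methylcyclopentyl]methyl}-2,6-dimethylhept-6-ene-2,4-diol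
Product: 15 (1S,2S,3S)-3-methyl-2-{[(5S,6S)-2,2,4,4-tetramethyl-6-(2-methylprop-2-en-1-yl)-1,3-dioxan-5-yl]methyl}cyclopentan-1-ol
Conditions: Me2C(OMe)2, PPTS (cat.), CH2Cl2, rt
Reagents that add atoms: 2,2-dimethoxypropane, COC(C)(C)OC
Why: Acid-catalysed acetonide formation ties only the O8/O11 1,3-diol into a six-membered ring, leaving the isolated C1 hydroxyl free and placing the C6 and C9 arms trans-diequatorial on the dioxane.

**Step 10**
Reactants: 15 (1S,2S,3S)-3-methyl-2-{[(5S,6S)-2,2,4,4-tetramethyl-6-(2-methylprop-2-en-1-yl)-1,3-dioxan-5-yl]methyl}cyclopentan-1-ol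
Product: 16 (2S,3S)-3-methyl-2-{[(5S,6S)-2,2,4,4-tetramethyl-6-(2-methylprop-2-en-1-yl)-1,3-dioxan-5-yl]methyl}cyclopentan-1-one
Conditions: Dess–Martin periodinane, NaHCO3, CH2Cl2, 0 °C to rt
Reagents that add atoms: none
Why: Buffered Dess–Martin oxidation converts the C1 carbinol into the ketone under non-basic conditions, so the adjacent cis C5 center should not epimerize.

**Step 11**
Reactants: 16 (2S,3S)-3-methyl-2-{[(5S,6S)-2,2,4,4-tetramethyl-6-(2-methylprop-2-en-1-yl)-1,3-dioxan-5-yl]methyl}cyclopentan-1-one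
Product: 17 (5S,6S)-2,2,4,4-tetramethyl-5-{[(1S,2S)-2-methyl-5-methylidenecyclopentyl]methyl}-6-(2-methylprop-2-en-1-yl)-1,3-dioxane
Conditions: Cp2TiMe2 (3 equiv), toluene/THF, 65 °C, dark
Reagents that add atoms: dimethyltitanocene, C[Ti](C)(C1C=CC=C1)C1C=CC=C1
Why: Petasis methylenation (non-basic titanium methylidene) turns the enolizable ketone into the exocyclic 1,1-disubstituted olefin without epimerization at C5, which is configurationally fixed from here on.

**Step 12**
Reactants: 17 (5S,6S)-2,2,4,4-tetramethyl-5-{[(1S,2S)-2-methyl-5-methylidenecyclopentyl]methyl}-6-(2-methylprop-2-en-1-yl)-1,3-dioxane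
Product: 18 8,11-O-isopropylidene-(4S,5S,7S,8S)-guai-1(10)-ene-8,11-diol (tricyclic acetonide)
Conditions: RuCl2(=CH–C6H4-2-OiPr)[1,3-bis(2-methylphenyl)imidazolidin-2-ylidene] (10 mol %, two portions), 2,6-dichloro-1,4-benzoquinone (10 mol %), toluene (0.005 M), 90 °C, Ar sparge
Reagents that add atoms: none
Why: The ruthenium alkylidene loads onto the less hindered C10=CH2 olefin, adds [2+2] to the C1=CH2 olefin, and cycloreversion of the ruthenacyclobutane forms the C1=C10 double bond and releases ethene, which is swept out. The closest known reaction type is ring-closing metathesis of two 1,1-disubstituted olefins to tetrasubstituted cycloalkenes with ruthenium catalysts bearing small N-aryl carbene ligands. The seven-membered carbocycle (C1, C5, C6, C7, C8, C9, C10) is closed by this single olefin-metathesis ring closure, fused to the cyclopentane at C1–C5 and trans-fused to the dioxane at C7–C8. No stereocenter is created, and C4, C5, C7 and C8 are carried through unchanged. The step needs cyclization to win over oligomerization and over olefin migration; the trans-diequatorial acetonide pre-folds the two arms, high dilution disfavours intermolecular metathesis, the quinone intercepts ruthenium hydrides, and the tetrasubstituted product should not re-enter the cycle.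

**Step 13**
Reactants: 18 tricyclic acetonide
Product: 19 (3S,3aS,5S,6S)-5-(2-hydroxypropan-2-yl)-3,8-dimethyl-1,2,3,3a,4,5,6,7-octahydroazulen-6-ol
Conditions: PPTS (20 mol %), MeOH, rt
Reagents that add atoms: none
Why: Mild acid-catalysed transketalization removes the crowded tetramethyl-1,3-dioxane under conditions that should neither ionize the tertiary carbinol nor move the tetrasubstituted olefin.

**Step 14**
Reactants: 19 diol; 20 (2E)-3-(4-acetoxy-3-methoxyphenyl)prop-2-enoic acid (O-acetylferulic acid)
Product: 21 (3S,3aS,5S,6S)-5-(2-hydroxypropan-2-yl)-3,8-dimethyl-1,2,3,3a,4,5,6,7-octahydroazulen-6-yl (2E)-3-(4-acetoxy-3-methoxyphenyl)prop-2-enoate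
Conditions: DCC, DMAP (cat.), CH2Cl2, 0 °C to rt
Reagents that add atoms: none
Why: Steglich esterification acylates the secondary C8 hydroxyl selectively because the tertiary C11 hydroxyl is inert to carbodiimide/DMAP acylation, and the C8 configuration is retained since its C–O bond is not broken.

**Step 15**
Reactants: 21 O-acetyl ester
Product: 22 (3S,3aS,5S,6S)-5-(2-hydroxypropan-2-yl)-3,8-dimethyl-1,2,3,3a,4,5,6,7-octahydroazulen-6-yl (2E)-3-(4-hydroxy-3-methoxyphenyl)prop-2-enoate (target)
Conditions: pyrrolidine (3 equiv), CH2Cl2, 0 °C to rt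
Reagents that add atoms: none
Why: Aminolysis of the activated aryl acetate by pyrrolidine should be much faster than attack on the hindered secondary cinnamate, releasing the free phenol.

**Compound list**
1 | (S)-citronellal, (3S)-3,7-dimethyloct-6-enal | C[C@@H](CCC=C(C)C)CC=O | starting material
2 | (3S)-3,7-dimethyl-2-methylideneoct-6-enal | C[C@@H](CCC=C(C)C)C(=C)C=O | intermediate
3 | (5S)-5-methylcyclopent-1-ene-1-carbaldehyde | C[C@H]1CCC=C1C=O | intermediate
4 | bisborylated intermediate (BH2 on C1, O-BH2 on C6; representative form) | C[C@H]1CC[C@H](B)[C@H]1COB | intermediate (not isolated)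
5 | (1S,2R,3S)-2-(hydroxymethyl)-3-methylcyclopentan-1-ol | C[C@H]1CC[C@H](O)[C@H]1CO | intermediate
6 | cyclic sulfite of 5 (2-oxide, both sulfur epimers) | C[C@H]1CC[C@@H]2OS(=O)OC[C@@H]12 | intermediate (not isolated)
7 | (4aR,5S,7aS)-5-methylhexahydrocyclopenta[d][1,3,2]dioxathiine 2,2-dioxide | C[C@H]1CC[C@@H]2OS(=O)(=O)OC[C@@H]12 | intermediate
8 | ethyl (3R)-4-chloro-3-hydroxybutanoate | CCOC(=O)C[C@@H](O)CCl | starting material
9 | ethyl 2-[(2R)-oxiran-2-yl]acetate | CCOC(=O)C[C@@H]1CO1 | intermediate
10 | ethyl (3S)-3-hydroxy-5-methylhex-5-enoate | CCOC(=O)C[C@@H](O)CC(C)=C | intermediate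
11 | dilithio dianion of 10 (alkoxide-enolate) | [Li+].[Li+].CCOC([O-])=C[C@@H]([O-])CC(C)=C | intermediate (not isolated)
12 | lithium alkyl sulfate of 13 (C1–OSO3Li, O8 lithium alkoxide) | [Li+].[Li+].CCOC(=O)[C@@H](C[C@H]1[C@@H](C)CC[C@@H]1OS(=O)(=O)[O-])[C@@H]([O-])CC(C)=C | intermediate (not isolated)
13 | ethyl (2S,3S)-3-hydroxy-2-{[(1S,2S,5S)-2-hydroxy-5-methylcyclopentyl]methyl}-5-methylhex-5-enoate | CCOC(=O)[C@@H](C[C@H]1[C@@H](C)CC[C@@H]1O)[C@@H](O)CC(C)=C | intermediate
14 | (3S,4S)-3-{[(1S,2S,5S)-2-hydroxy-5-methylcyclopentyl]methyl}-2,6-dimethylhept-6-ene-2,4-diol | CC(C)(O)[C@@H](C[C@H]1[C@@H](C)CC[C@@H]1O)[C@@H](O)CC(C)=C | intermediate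
15 | (1S,2S,3S)-3-methyl-2-{[(5S,6S)-2,2,4,4-tetramethyl-6-(2-methylprop-2-en-1-yl)-1,3-dioxan-5-yl]methyl}cyclopentan-1-ol | CC1(C)O[C@@H](CC(C)=C)[C@H](C[C@H]2[C@@H](C)CC[C@@H]2O)C(C)(C)O1 | intermediate
16 | (2S,3S)-3-methyl-2-{[(5S,6S)-2,2,4,4-tetramethyl-6-(2-methylprop-2-en-1-yl)-1,3-dioxan-5-yl]methyl}cyclopentan-1-one | CC1(C)O[C@@H](CC(C)=C)[C@H](C[C@H]2[C@@H](C)CCC2=O)C(C)(C)O1 | intermediate
17 | (5S,6S)-2,2,4,4-tetramethyl-5-{[(1S,2S)-2-methyl-5-methylidenecyclopentyl]methyl}-6-(2-methylprop-2-en-1-yl)-1,3-dioxane | CC1(C)O[C@@H](CC(C)=C)[C@H](C[C@H]2[C@@H](C)CCC2=C)C(C)(C)O1 | intermediate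
18 | 8,11-O-isopropylidene-(4S,5S,7S,8S)-guai-1(10)-ene-8,11-diol | CC1(C)O[C@H]2CC(C)=C3CC[C@H](C)[C@@H]3C[C@@H]2C(C)(C)O1 | intermediate
19 | (3S,3aS,5S,6S)-5-(2-hydroxypropan-2-yl)-3,8-dimethyl-1,2,3,3a,4,5,6,7-octahydroazulen-6-ol | O[C@H]1CC(C)=C2CC[C@H](C)[C@@H]2C[C@@H]1C(C)(C)O | intermediate
20 | (2E)-3-(4-acetoxy-3-methoxyphenyl)prop-2-enoic acid | COc1cc(/C=C/C(=O)O)ccc1OC(C)=O | starting material
21 | O-acetylferulate of 19 at O8 | COc1cc(/C=C/C(=O)O[C@H]2CC(C)=C3CC[C@H](C)[C@@H]3C[C@@H]2C(C)(C)O)ccc1OC(C)=O | intermediate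
22 | (3S,3aS,5S,6S)-5-(2-hydroxypropan-2-yl)-3,8-dimethyl-1,2,3,3a,4,5,6,7-octahydroazulen-6-yl (2E)-3-(4-hydroxy-3-methoxyphenyl)prop-2-enoate | COc1cc(/C=C/C(=O)O[C@H]2CC(C)=C3CC[C@H](C)[C@@H]3C[C@@H]2C(C)(C)O)ccc1O | target

**Totals**
Total step count: 15. Longest linear sequence: 13 steps (steps 1–4 and 7–15, from 1).

**Steps most likely to fail**

1. Step 12. The two hindered 1,1-disubstituted olefins may fail to engage the catalyst, or ruthenium hydrides may move the C1 methylidene into the ring and erase C5. The fallback sets out from ketone 16. Ozonolysis of its methallyl olefin (O3, CH2Cl2/MeOH, −78 °C; Me2S) should give the diketone F1. Intramolecular McMurry coupling of the C1 and C10 carbonyls of F1 (TiCl3(DME)1.5, Zn–Cu couple, DME, reflux, slow addition) should then form the tetrasubstituted olefin and come back to the route at 18.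

2. Step 7. The strongly basic dianion may cause elimination of the cyclic sulfate, attack its secondary carbon, or react too slowly at the β-branched primary carbon. The fallback sets out from diol 5. Selective iodination of the primary hydroxyl (I2, PPh3, imidazole) should give the iodo alcohol F2, and silylation (Et3SiCl, imidazole, DMF) the protected iodide F3. Alkylation of dianion 11 with F3 in THF/DMPU (−78 to −10 °C) should give the silyl ether F4 with the same anti sense. HF·pyridine in THF then removes the silyl group and the sequence comes back at 13.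

3. Step 11. The titanium reagent may enolize the hindered ketone, with loss of the cis C5 configuration or incomplete olefination. The fallback sets out from ketone 16. Addition of Me3SiCH2Li/CeCl3 (a non-basic organocerium reagent, THF, −78 °C) to the C1 carbonyl should give the β-hydroxysilane F5. KH in THF then induces syn-elimination (Peterson olefination) and the sequence comes back at 17.

**Further compounds**
F1 | step 12 | (2S,3S)-3-methyl-2-{[(5S,6S)-2,2,4,4-tetramethyl-6-(2-oxopropyl)-1,3-dioxan-5-yl]methyl}cyclopentan-1-one | CC1(C)O[C@@H](CC(C)=O)[C@H](C[C@H]2[C@@H](C)CCC2=O)C(C)(C)O1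
F2 | step 7 | (1S,2S,3S)-2-(iodomethyl)-3-methylcyclopentan-1-ol | C[C@H]1CC[C@H](O)[C@H]1CI
F3 | step 7 | triethyl{[(1S,2S,3S)-2-(iodomethyl)-3-methylcyclopentyl]oxy}silane | C[C@H]1CC[C@H](O[Si](CC)(CC)CC)[C@H]1CI
F4 | step 7 | ethyl (2S,3S)-3-hydroxy-5-methyl-2-({(1S,2S,5S)-2-methyl-5-[(triethylsilyl)oxy]cyclopentyl}methyl)hex-5-enoate | CCOC(=O)[C@@H](C[C@H]1[C@@H](C)CC[C@@H]1O[Si](CC)(CC)CC)[C@@H](O)CC(C)=C
F5 | step 11 | (2S,3S)-3-methyl-2-{[(5S,6S)-2,2,4,4-tetramethyl-6-(2-methylprop-2-en-1-yl)-1,3-dioxan-5-yl]methyl}-1-[(trimethylsilyl)methyl]cyclopentan-1-ol (C1 epimers) | CC1(C)O[C@@H](CC(C)=C)[C@H](C[C@H]2[C@@H](C)CCC2(O)C[Si](C)(C)C)C(C)(C)O1
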